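## Structural features

The target is an unsymmetrical dimer of two constitutionally identical lignan units. Each unit is a γ-butyrolactone (C2 carbonyl, C3 tertiary carbinol, C4 methine, C5 OCH2) carrying one 4-hydroxy-3-methoxybenzyl group on C3 and one on C4. The units are joined by a single aryl–aryl bond between ring B (C3 benzyl ring of lactone 1) and ring C (C4 benzyl ring of lactone 2), ortho to each phenol. The core is therefore a 2,2'-dihydroxy-3,3'-dimethoxybiphenyl with one ortho substituent per ring, so the axis rotates freely and is not a stereo element. Each lactone holds two adjacent stereocentres, the quaternary C3 (R) and the methine C4 (R), with the benzyl groups trans and the hydroxyl cis to the C4 benzyl; the two pairs are remote and must be set independently. Fragile sites are the four electron-rich phenols and the α-hydroxy lactones, which open in base, translactonise if a free CH2OH sits on C4, and eliminate if a leaving group on C3 is placed β to a carbonyl. The real difficulty is the 5–5' biaryl between two almost identical guaiacyl rings that hang on different positions of two almost identical lactones, so any oxidative or statistical coupling is unselective. The key step uses the fact that ring B is a 1,3,4,5-tetrasubstituted benzene with OMe, OH and aryl contiguous. The CH2-bearing carbon, the adjacent CH, the aryl-bearing carbon and the oxygen-bearing carbon map onto C6, C5, C4 and C3 of a 2-pyrone, and the C(OMe)–CH edge onto a ketene acetal. The ring B–ring C bond is then the former aldehyde–aryl bond of an o-vanillin and is never made by coupling.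

## Logic of the disconnections

42 back to 41 and 39: no skeletal bond is cut. The O–CH2Ph bonds on rings A and C are restored first, then the O–acetyl bonds on rings B and D and the O–Si bonds at C3 of both lactones. Hydrogenolysis is placed last because the free tetraphenol is the most oxidation-prone compound of the route. The forward solvolysis must not touch stereocentres, which holds because C3 is quaternary and C4 is not acidic, and a lactone opened by methoxide must reclose in acid.

39 back to 26 and 37: the bond between the ring C carbon para to its oxygen and the CH2 on C4 of lactone 2 is cut. It is the only acyclic C–C bond that divides the molecule into two halves of similar size with all four stereocentres already in place. The gain is full convergence. The forward step needs a carbon–zinc bond (38) formed beside a lactone, an aryl ester and a silyl ether, and a reductive elimination that outruns β-hydride elimination.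

26 back to 22 and 23: two bonds of ring B are cut, between the CH2-bearing carbon and the neighbouring CH, and between the acetoxy carbon and the methoxy carbon. This turns the biaryl problem into a ring synthesis in which the aryl–aryl bond pre-exists as an aryl–C4 bond of a pyrone. The gain is that no cross-coupling between two similar guaiacyl rings is needed and the OMe/OAc/aryl sequence is fixed by the connectivity of 22. The forward step must be regioselective and must run under neutral thermal conditions that leave the silyl ether, the lactone and the aryl bromide untouched.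

22 back to 20, 19, then 18 and 12: the pyrone O1–C2 bond (an enol ester) and the pyrone C4–C5 bond are cut. This exposes a δ-keto α-keto acid that is the alkylation product of an α-keto ester with a bromomethyl ketone. The gain is two fragments of equal complexity, one carrying lactone 1 and one carrying ring C. The forward sequence needs C- rather than O-alkylation of an ambident enolate and six-ring closure through the carboxyl rather than five-ring closure through the C2 oxygen.

18 back to 16, 14 with 15, and 13: the C=C bond made from the aldehyde carbon is cut, then the benzyl ether. The aldehyde carbon of 13 becomes the ring B carbon bonded to ring C, and bromine is already at the ring C position that later receives the CH2 of lactone 2. The demands are routine: an olefination of a hindered aldehyde and an enamide hydrolysis that spares the aryl benzyl ether.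

12 back to 11, then 8 and 9: the ketone oxygen is traded for a methylene carbon and the bond from C3 of lactone 1 to its new CH2 is cut. The three-carbon bis-electrophile 9 delivers the CH2–C(=X)–CH2Br unit in one alkylation. The forward alkylation must occur anti to the C4 benzyl group to set the quaternary C3, and the tertiary alkoxide must be capped before it attacks the allylic bromide.

8 back to 6, 5, 4, then 3 and 2, and 2 back to 1: the ring C5–O bond and the bond from C4 to its benzyl CH2 are cut. This reaches a chiral-pool hydroxy diester whose carbinol carbon directs the alkylation. The gain is that C4 of lactone 1 comes from a commodity compound. The demands are anti-selective dianion alkylation and reduction of only the carboxyl that is not α to the hydroxyl, which the dioxolanone in 6 secures.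

37 back to 36, 35, 34, then 32 and 2: the C–I bond is traced to a benzyloxymethyl group and the bond from C3 of lactone 2 to the ring D CH2 is cut. The same bromide 2 that serves ring A is reused. The forward alkylation must again go anti to the C4 substituent, and the freed CH2OH of 35 must be iodinated before it can translactonise.

32 back to 30, 29, 28, then 3 and 27: the ring C5–O bond and the bond from C4 to the oxygenated CH2 are cut, in parallel with the route to 8. The gain is that both lactones draw their absolute configuration from the same enantiomer of 3. The forward alkylation must occur on carbon, not on the alkoxide oxygen, with a small and reactive electrophile.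

## Other disconnections considered

Alternative 1: The cut is made inside each lactone at O–C3 and C4–C5; the retron is a 2-isoxazoline. The precursor is the biaryl bis(allylic alcohol) A2 with two (E)-2-benzyl-4-arylbut-2-en-1-ol units. In the forward step a bromonitrile oxide released in situ would add twice under zinc alkoxide and tartrate direction to give the bis(3-bromo-2-isoxazoline) A1. Oxygen goes to the fully substituted carbon; CH2OH is the later C2 and the C(Br)=N carbon the later C5.
- In favour: suprafacial addition to the (E) alkene fixes the C3/C4 relationship, which becomes trans-dibenzyl once the lactone is closed. Absolute configuration comes from a reagent and not from the chiral pool. All four stereocentres arise in one two-directional operation.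
- Against: A2 already contains the unsymmetrical biaryl, so that bond would still need a cross-coupling of two differentiated guaiacyl rings, plus two trisubstituted alkenes of defined geometry. Tartrate-directed nitrile oxide additions are best founded on less substituted allylic alcohols; a halonitrile oxide on a 2-benzyl trisubstituted alkene, twice, is an extrapolation. Each half then needs N–O cleavage, conversion of C(Br)=N into CH2OH and oxidation of CH2OH to the acid.
- Comparison: on structure, A1 solves the lactones and leaves the biaryl, while the chosen plan solves the biaryl by ring synthesis and takes the stereocentres from 3. On mechanism both key steps are concerted cycloadditions, but here the step must create four stereocentres under catalyst control, whereas the pyrone annulation creates none and cannot fail stereochemically. On stereocentres per step and independence from chiral-pool sequences the alternative is the better. On total length it should be about equal once the biaryl, alkene and redox steps are counted. Protecting-group load is equal.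

Alternative 2: The cut is made at lactone 2 only: the C4–CH2(ring C) bond, with that CH2 as a dithiane carbon, and the C3–CH2(ring D) bond. The acceptor is the 3-benzyloxy-5-menthyloxybutenolide A4, which carries the (1S,2R,5S)-menthyl group. In the forward step the lithiated biaryl dithiane A5 would add to C4 anti to the menthyloxy group, and the enolate would be benzylated by the ring D bromide anti to the new C4 substituent, giving A3.
- In favour: one pot forms both benzylic C–C bonds and both stereocentres of lactone 2 under control of a recoverable auxiliary. The trans-dibenzyl relationship is the inherent outcome. The C5 acetal is a latent CH2 that leaves the carbonyl at the right carbon.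
- Against: the enol ether oxygen on C3 of A4 pushes electron density onto C4 and weakens the acceptor. The intermediate enolate is tetrasubstituted and α-oxygenated, so C-benzylation beside the dithiane builds a very crowded quaternary centre, and O-alkylation or simple protonation may compete. Later desulfurisation with Raney nickel is hard to reconcile with benzyl ethers, and sulfur residues burden the final hydrogenolysis. Only lactone 2 is made: lactone 1 must still be grown from the silyloxymethyl handle, and the biaryl of A5 must come from a cross-coupling.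
- Comparison: on structure, A3 fixes one lactone on a pre-made biaryl, while the chosen plan makes the biaryl last-but-one and brings both lactones in complete. On mechanism it is an ionic conjugate addition–alkylation against a pericyclic annulation. For lactone 2 alone the alternative is the better in step economy, since the chosen plan spends eight steps on 37. Over the whole molecule the chosen plan should be shorter and avoids sulfur. The way the second quaternary centre would be made (alkylation of a lactone enediolate) is equal in both.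

Alternative 3: The cut is the C3–C4 bond of both lactones. The precursor is the bis(allylic ester) A7, each half an α-benzyloxy-β-arylpropanoate of a 5-arylpent-3-en-2-ol. In the forward step, double enolisation and silylation would give the chelated bis(silyl ketene acetal), and two chair-like [3,3] shifts would give the diacid A6 with an (E)-propenyl group on each C4 as latent C5.
- In favour: four stereocentres, two of them quaternary, arise in one pot by chirality transfer from two secondary allylic alcohols. The sigmatropic shift is reliable for crowded C–C bonds. The precursors are acyclic and assembled by two esterifications.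
- Against: with a chelate-controlled enolate and a chair, the trans-dibenzyl arrangement requires (Z)-configured allylic esters with (R) carbinol centres, as drawn for A7. Two different enantiopure (Z)-allylic alcohols are therefore needed. Enolate geometry at a hindered α-alkoxy ester rests on chelation alone, and any leakage at one site multiplies over two. Two propenyl groups must then be ozonised beside four electron-rich rings, reduced and lactonised. The biaryl must again come from a cross-coupling.
- Comparison: on structure, A6 has both C3–C4 bonds and all stereocentres but still lacks both lactone rings and presupposes the biaryl. On mechanism both plans rest on a pericyclic key step, but the Claisen step must deliver four stereocentres while the pyrone annulation delivers none. On stereocentre economy and two-directional processing the alternative is the better; on protecting groups it is equal. The chosen plan is the better in that it needs neither a biaryl coupling nor four separately made stereodefined fragments.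

Key step: step 14

Remark on the chemistry: both tertiary C3 hydroxyls are carried as triethylsilyl ethers and the pyrone oxygen and ring D phenol as acetates, because an ester on C3 of lactone 1 would be a β-leaving group next to the ketone and pyrone CH2 formed on the way; the biaryl axis is taken as freely rotating and is given no descriptor.

## Route

Step 1
Reactants: 1 4-(benzyloxy)-3-methoxybenzyl alcohol
Product: 2 4-(benzyloxy)-3-methoxybenzyl bromide
Conditions: PBr3 (0.4 equiv), Et2O, 0 °C
Reagents that add atoms: phosphorus tribromide, BrP(Br)Br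
Why: Bromination of an electron-rich benzylic alcohol through its phosphite ester (nucleophilic displacement by bromide); the bromide is made in one batch and used fresh in steps 2 and 19.

Step 2
Reactants: 3 dimethyl (R)-malate; 2 4-(benzyloxy)-3-methoxybenzyl bromide
Product: 4 dimethyl (2R,3S)-3-[4-(benzyloxy)-3-methoxybenzyl]-2-hydroxybutanedioate
Conditions: LiN(SiMe3)2 (2.2 equiv), THF, −78 °C; then 2, −78 → −15 °C
Reagents that add atoms: none
Why: Fráter–Seebach alkylation: the chelated alkoxide–enolate dianion is benzylated anti to the C2 oxygen, which sets C3 (S) from the existing C2 (R) centre. This carbon becomes C4 (R) of lactone 1.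

Step 3
Reactants: 4 dimethyl (2R,3S)-3-[4-(benzyloxy)-3-methoxybenzyl]-2-hydroxybutanedioate
Product: 5 (2R,3S)-3-[4-(benzyloxy)-3-methoxybenzyl]-2-hydroxybutanedioic acid
Conditions: KOH (4 equiv), MeOH/H2O, rt; then HCl to pH 1
Reagents that add atoms: potassium hydroxide, [K+].[OH-]
Why: Saponification of both methyl esters; the α-carbon of the dicarboxylate should not epimerise at room temperature because further deprotonation of the polyanion is unfavourable.

Step 4
Reactants: 5 (2R,3S)-3-[4-(benzyloxy)-3-methoxybenzyl]-2-hydroxybutanedioic acid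
Product: 6 (2S)-3-[4-(benzyloxy)-3-methoxyphenyl]-2-[(4R)-2,2-dimethyl-5-oxo-1,3-dioxolan-4-yl]propanoic acid
Conditions: Me2C(OMe)2, TsOH (cat.), CH2Cl2, rt
Reagents that add atoms: 2,2-dimethoxypropane, COC(C)(C)OC
Why: Acetalisation of an α-hydroxy acid: the five-membered dioxolanone forms in preference to the six-membered alternative, so the α-hydroxy carboxyl is masked and the other carboxyl stays free for reduction.

Step 5
Reactants: 6 (2S)-3-[4-(benzyloxy)-3-methoxyphenyl]-2-[(4R)-2,2-dimethyl-5-oxo-1,3-dioxolan-4-yl]propanoic acid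
Product: 8 (3R,4R)-4-[4-(benzyloxy)-3-methoxybenzyl]-3-hydroxydihydrofuran-2(3H)-one, via hydroxy dioxolanone 7 (not isolated)
Conditions: BH3·SMe2, THF, 0 °C → rt; MeOH; then TsOH (cat.), CH2Cl2, rt
Reagents that add atoms: none
Why: Chemoselective borane reduction of the free carboxylic acid (its acyloxyborane is reduced much faster than the dioxolanone carbonyl), then acid-catalysed translactonisation of the γ-hydroxy dioxolanone with loss of acetone. No stereocentre is touched.

Step 6
Reactants: 8 (3R,4R)-4-[4-(benzyloxy)-3-methoxybenzyl]-3-hydroxydihydrofuran-2(3H)-one; 9 3-bromo-2-(bromomethyl)prop-1-ene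
Product: 11 (3R,4R)-4-[4-(benzyloxy)-3-methoxybenzyl]-3-[2-(bromomethyl)prop-2-en-1-yl]-3-[(triethylsilyl)oxy]dihydrofuran-2(3H)-one, via lithium alkoxide 10 (not isolated)
Conditions: LiN(SiMe3)2 (2.3 equiv), THF, −78 °C; 9 (3 equiv), −78 → −45 °C; then Et3SiOTf (1.6 equiv), −78 → 0 °C
Reagents that add atoms: triethylsilyl trifluoromethanesulfonate, CC[Si](CC)(CC)OS(=O)(=O)C(F)(F)F
Why: Alkylation of the lactone enediolate by an allylic bromide on the face anti to the C4 benzyl group sets the quaternary C3 (R) with the new CH2 trans to the C4 substituent. The excess symmetrical dibromide (direct and allylic displacement give the same product) suppresses double alkylation, and the cold silyl triflate quench caps the tertiary alkoxide before it can close onto the allylic bromide.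

Step 7
Reactants: 11 (3R,4R)-4-[4-(benzyloxy)-3-methoxybenzyl]-3-[2-(bromomethyl)prop-2-en-1-yl]-3-[(triethylsilyl)oxy]dihydrofuran-2(3H)-one
Product: 12 (3R,4R)-4-[4-(benzyloxy)-3-methoxybenzyl]-3-(3-bromo-2-oxopropyl)-3-[(triethylsilyl)oxy]dihydrofuran-2(3H)-one
Conditions: O3, CH2Cl2/MeOH, NaHCO3, −78 °C; then Me2S, −78 → 0 °C
Reagents that add atoms: ozone, [O-][O+]=O
Why: Ozonolysis of the 1,1-disubstituted alkene, which should react far faster than the dialkoxyarene or the benzyl ether, gives the bromomethyl ketone directly. The reduction with Me2S is kept cold and short because α-bromo ketones alkylate sulfides on standing.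

Step 8
Reactants: 13 5-bromo-2-hydroxy-3-methoxybenzaldehyde
Product: 14 2-(benzyloxy)-5-bromo-3-methoxybenzaldehyde
Conditions: BnBr, K2CO3, DMF, rt
Reagents that add atoms: benzyl bromide, BrCc1ccccc1
Why: Williamson etherification of the acidic ortho-formyl phenoxide; the benzyl ether matches the one on ring A so that both leave in the last step.

Step 9
Reactants: 14 2-(benzyloxy)-5-bromo-3-methoxybenzaldehyde; 15 methyl 2-[(tert-butoxycarbonyl)amino]-2-(dimethoxyphosphoryl)acetate
Product: 16 methyl (Z)-3-[2-(benzyloxy)-5-bromo-3-methoxyphenyl]-2-[(tert-butoxycarbonyl)amino]prop-2-enoate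
Conditions: DBU, CH2Cl2, 0 °C → rt
Reagents that add atoms: none
Why: Horner–Wadsworth–Emmons olefination with a phosphonoglycinate gives the dehydroamino ester, a masked arylpyruvate. The aldehyde carbon becomes C4 of the pyrone and thus the ring B carbon bonded to ring C.

Step 10
Reactants: 16 methyl (Z)-3-[2-(benzyloxy)-5-bromo-3-methoxyphenyl]-2-[(tert-butoxycarbonyl)amino]prop-2-enoate
Product: 18 methyl 3-[2-(benzyloxy)-5-bromo-3-methoxyphenyl]-2-oxopropanoate, via enamino ester 17 (not isolated)
Conditions: CF3CO2H/CH2Cl2 (1:3), 0 °C → rt; then 1 M HCl, THF, rt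
Reagents that add atoms: water, O
Why: Acidolysis of the carbamate releases a primary enamine that tautomerises to the α-imino ester and is hydrolysed to the α-keto ester, which rests largely as its enol. The aryl benzyl ether and aryl bromide should tolerate the brief acid exposure.

Step 11
Reactants: 18 methyl 3-[2-(benzyloxy)-5-bromo-3-methoxyphenyl]-2-oxopropanoate; 12 (3R,4R)-4-[4-(benzyloxy)-3-methoxybenzyl]-3-(3-bromo-2-oxopropyl)-3-[(triethylsilyl)oxy]dihydrofuran-2(3H)-one
Product: 19 methyl 3-[2-(benzyloxy)-5-bromo-3-methoxyphenyl]-6-{(3R,4R)-4-[4-(benzyloxy)-3-methoxybenzyl]-2-oxo-3-[(triethylsilyl)oxy]tetrahydrofuran-3-yl}-2,5-dioxohexanoate (both C3 epimers)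
Conditions: NaH (1.0 equiv), THF, 0 °C; then 12, 0 °C → rt
Reagents that add atoms: none
Why: C-Alkylation of a stabilised α-keto ester enolate (acidity like a β-dicarbonyl compound, so it does not deprotonate the bromo ketone) by a primary α-bromo ketone in a bimolecular substitution. The tight sodium ion pair in THF and the soft electrophile should favour carbon over oxygen; the new benzylic stereocentre is irrelevant because it becomes sp2 in step 13.

Step 12
Reactants: 19 methyl 3-[2-(benzyloxy)-5-bromo-3-methoxyphenyl]-6-{(3R,4R)-4-[4-(benzyloxy)-3-methoxybenzyl]-2-oxo-3-[(triethylsilyl)oxy]tetrahydrofuran-3-yl}-2,5-dioxohexanoate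
Product: 20 3-[2-(benzyloxy)-5-bromo-3-methoxyphenyl]-6-{(3R,4R)-4-[4-(benzyloxy)-3-methoxybenzyl]-2-oxo-3-[(triethylsilyl)oxy]tetrahydrofuran-3-yl}-2,5-dioxohexanoic acid
Conditions: LiOH (1.2 equiv), THF/H2O, 0 °C; then HCl to pH 3
Reagents that add atoms: lithium hydroxide, [Li+].[OH-]
Why: Selective saponification: an α-keto ester is hydrolysed much faster than the hindered γ-lactone, which would in any case reclose on acidification. The silyloxy group on C3 is a poor leaving group, so β-elimination should not compete in the cold.

Step 13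
Reactants: 20 3-[2-(benzyloxy)-5-bromo-3-methoxyphenyl]-6-{(3R,4R)-4-[4-(benzyloxy)-3-methoxybenzyl]-2-oxo-3-[(triethylsilyl)oxy]tetrahydrofuran-3-yl}-2,5-dioxohexanoic acid
Product: 22 4-[2-(benzyloxy)-5-bromo-3-methoxyphenyl]-6-({(3R,4R)-4-[4-(benzyloxy)-3-methoxybenzyl]-2-oxo-3-[(triethylsilyl)oxy]tetrahydrofuran-3-yl}methyl)-2-oxo-2H-pyran-3-yl acetate, via mixed anhydride enol acetate 21 (not isolated)
Conditions: Ac2O, pyridine, DMAP (cat.), 0 °C → rt; then 70 °C
Reagents that add atoms: acetic anhydride, CC(=O)OC(C)=O
Why: Enol-lactonisation of a δ-keto acid: acetylation first caps the C2 enol, which shuts off five-ring Paal–Knorr closure, and activates the carboxyl as a mixed anhydride. The enol oxygen of the C5 ketone is then acylated intramolecularly (6-exo-trig) to give the 2-pyrone; the favoured enol acetate geometry (aryl trans to the carboxyl) is the one that can close.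

Step 14
Reactants: 22 4-[2-(benzyloxy)-5-bromo-3-methoxyphenyl]-6-({(3R,4R)-4-[4-(benzyloxy)-3-methoxybenzyl]-2-oxo-3-[(triethylsilyl)oxy]tetrahydrofuran-3-yl}methyl)-2-oxo-2H-pyran-3-yl acetate; 23 1,1-dimethoxyethene
Product: 26 2'-(benzyloxy)-5'-bromo-3,3'-dimethoxy-5-({(3R,4R)-4-[4-(benzyloxy)-3-methoxybenzyl]-2-oxo-3-[(triethylsilyl)oxy]tetrahydrofuran-3-yl}methyl)biphenyl-2-yl acetate, via bicyclic lactone adduct 24 (not isolated), via dimethoxycyclohexadiene 25 (not isolated)
Conditions: 23 (10 equiv), PhMe, base-washed sealed tube, 130 °C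
Reagents that add atoms: none
Why: Inverse-electron-demand Diels–Alder reaction: the 2-pyrone, whose acetoxy group is net electron-withdrawing on the σ frame, is the electron-poor 4π partner and the ketene acetal the electron-rich 2π partner; bonding is concerted but asynchronous, the nucleophilic CH2 of 23 reaching C6 (the δ-terminus of the dienoate) ahead of the acetal carbon reaching C3. The bridged 2-oxabicyclo[2.2.2]octenone 24 loses CO2 by retro-[4+2] cycloreversion to diene 25, and 1,2-elimination of methanol, which excess 23 scavenges as the orthoester, makes ring B aromatic. The closest known reaction type is the benzannulation of 2-pyrones with ketene acetals to alkoxyarenes, applied here to a 3-acyloxy-4-aryl-6-alkyl pyrone that should need more heat than ester-activated pyrones. Ring B is closed by an intermolecular [4+2] annulation that makes both new C–C bonds in one step (ring B numbered from the CH2-bearing carbon: C1–C6 and C4–C5), not by an exo or endo cyclisation of a chain. No stereocentre is created: the two bridgehead centres of 24 vanish on aromatisation, the lactone centres are quaternary or non-acidic and inert to neutral thermolysis, and the biaryl axis with one ortho substituent per ring rotates freely. The selectivity needed is regiochemical (OMe next to OAc, the new CH next to the CH2 arm) and is secured by the matched polarisation of the dienoate and the ketene acetal. Chemoselectivity rests on neutral, acid-free conditions under which the silyl ether, the lactone, the enol acetate and the aryl bromide are spectators.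

Step 15
Reactants: 3 dimethyl (R)-malate; 27 benzyl chloromethyl ether
Product: 28 dimethyl (2R,3S)-3-[(benzyloxy)methyl]-2-hydroxybutanedioate
Conditions: LiN(SiMe3)2 (2.2 equiv), THF, −78 °C; then 27 (1.05 equiv), −78 → −30 °C
Reagents that add atoms: none
Why: Fráter–Seebach alkylation with a reactive chloromethyl ether: at low temperature the enolate carbon of the dianion is far more nucleophilic than the aggregated lithium alkoxide. Attack anti to the C2 oxygen sets C3 (S), the future C4 of lactone 2.

Step 16
Reactants: 28 dimethyl (2R,3S)-3-[(benzyloxy)methyl]-2-hydroxybutanedioate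
Product: 29 (2R,3S)-3-[(benzyloxy)methyl]-2-hydroxybutanedioic acid
Conditions: KOH (4 equiv), MeOH/H2O, rt; then HCl to pH 1
Reagents that add atoms: potassium hydroxide, [K+].[OH-]
Why: Saponification of both methyl esters, as in step 3; the alkyl benzyl ether is inert to hydroxide.

Step 17
Reactants: 29 (2R,3S)-3-[(benzyloxy)methyl]-2-hydroxybutanedioic acid
Product: 30 (2S)-3-(benzyloxy)-2-[(4R)-2,2-dimethyl-5-oxo-1,3-dioxolan-4-yl]propanoic acid
Conditions: Me2C(OMe)2, TsOH (cat.), CH2Cl2, rt
Reagents that add atoms: 2,2-dimethoxypropane, COC(C)(C)OC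
Why: Selective dioxolanone formation from the α-hydroxy acid, as in step 4, leaves the other carboxyl free.

Step 18
Reactants: 30 (2S)-3-(benzyloxy)-2-[(4R)-2,2-dimethyl-5-oxo-1,3-dioxolan-4-yl]propanoic acid
Product: 32 (3R,4R)-4-[(benzyloxy)methyl]-3-hydroxydihydrofuran-2(3H)-one, via hydroxy dioxolanone 31 (not isolated)
Conditions: BH3·SMe2, THF, 0 °C → rt; MeOH; then TsOH (cat.), CH2Cl2, rt
Reagents that add atoms: none
Why: Borane reduction of the free acid and acid-catalysed translactonisation with loss of acetone, as in step 5. The two CH2O arms on C4 stay distinct because one is a benzyl ether, so the C4 configuration is kept.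

Step 19
Reactants: 32 (3R,4R)-4-[(benzyloxy)methyl]-3-hydroxydihydrofuran-2(3H)-one; 2 4-(benzyloxy)-3-methoxybenzyl bromide
Product: 34 (3R,4R)-3-[4-(benzyloxy)-3-methoxybenzyl]-4-[(benzyloxy)methyl]-3-[(triethylsilyl)oxy]dihydrofuran-2(3H)-one, via lithium alkoxide 33 (not isolated)
Conditions: LiN(SiMe3)2 (2.3 equiv), THF, −78 °C; 2 (1.3 equiv), −78 → −40 °C; then Et3SiOTf (1.6 equiv), −78 → 0 °C
Reagents that add atoms: triethylsilyl trifluoromethanesulfonate, CC[Si](CC)(CC)OS(=O)(=O)C(F)(F)F
Why: Benzylation of the lactone enediolate anti to the C4 benzyloxymethyl group sets the quaternary C3 (R) of lactone 2 with the ring D benzyl trans to the C4 arm. The silyl triflate quench protects the tertiary alkoxide in the same flask.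

Step 20
Reactants: 34 (3R,4R)-3-[4-(benzyloxy)-3-methoxybenzyl]-4-[(benzyloxy)methyl]-3-[(triethylsilyl)oxy]dihydrofuran-2(3H)-one
Product: 35 (3R,4R)-3-(4-hydroxy-3-methoxybenzyl)-4-(hydroxymethyl)-3-[(triethylsilyl)oxy]dihydrofuran-2(3H)-one
Conditions: H2 (1 atm), Pd/C, EtOAc, rt
Reagents that add atoms: none
Why: Hydrogenolysis of the alkyl and the aryl benzyl ether under neutral conditions, which the tertiary silyl ether survives. The freed CH2OH is kept away from acid and base, which would let it translactonise onto C2 and scramble C4, and is iodinated at once.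

Step 21
Reactants: 35 (3R,4R)-3-(4-hydroxy-3-methoxybenzyl)-4-(hydroxymethyl)-3-[(triethylsilyl)oxy]dihydrofuran-2(3H)-one
Product: 36 (3R,4R)-3-(4-hydroxy-3-methoxybenzyl)-4-(iodomethyl)-3-[(triethylsilyl)oxy]dihydrofuran-2(3H)-one
Conditions: PPh3, I2, imidazole, CH2Cl2, 0 °C → rt, dark
Reagents that add atoms: iodine, II
Why: Appel-type iodination of the primary alcohol (iodide displaces the alkoxyphosphonium group at CH2, so C4 is untouched). The phenol can only form a reversible aryloxyphosphonium species and is returned on work-up.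

Step 22
Reactants: 36 (3R,4R)-3-(4-hydroxy-3-methoxybenzyl)-4-(iodomethyl)-3-[(triethylsilyl)oxy]dihydrofuran-2(3H)-one
Product: 37 4-({(3R,4R)-4-(iodomethyl)-2-oxo-3-[(triethylsilyl)oxy]tetrahydrofuran-3-yl}methyl)-2-methoxyphenyl acetate
Conditions: Ac2O, Et3N, DMAP (cat.), CH2Cl2, 0 °C
Reagents that add atoms: acetic anhydride, CC(=O)OC(C)=O
Why: Fast acylation of the phenol removes the only acidic proton before the carbon–zinc bond is made, and puts on ring D the same group that ring B carries.

Step 23
Reactants: 26 2'-(benzyloxy)-5'-bromo-3,3'-dimethoxy-5-({(3R,4R)-4-[4-(benzyloxy)-3-methoxybenzyl]-2-oxo-3-[(triethylsilyl)oxy]tetrahydrofuran-3-yl}methyl)biphenyl-2-yl acetate; 37 4-({(3R,4R)-4-(iodomethyl)-2-oxo-3-[(triethylsilyl)oxy]tetrahydrofuran-3-yl}methyl)-2-methoxyphenyl acetate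
Product: 39 fully protected dimer (rings A and C O-benzyl; rings B and D O-acetyl; C3 of both lactones O-triethylsilyl; both lactones 3R,4R), via alkylzinc iodide 38 (not isolated)
Conditions: 37 (1.5 equiv), Zn dust (Me3SiCl, BrCH2CH2Br), DMF, rt; then 26, Pd2(dba)3 (2.5 mol %), SPhos (10 mol %), THF/DMF, 45 °C
Reagents that add atoms: none
Why: Negishi sp3–sp2 cross-coupling: zinc inserts into the primary C–I bond to give an alkylzinc iodide that tolerates lactone, aryl acetate and silyl ether. Oxidative addition of the unhindered aryl bromide to the zerovalent palladium–SPhos catalyst, transmetalation and fast reductive elimination from the bulky biarylphosphine complex should outpace β-hydride elimination; C4 of lactone 2 is not part of the reacting bond and keeps its configuration.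

Step 24
Reactants: 39 fully protected dimer (rings A and C O-benzyl; rings B and D O-acetyl; C3 of both lactones O-triethylsilyl)
Product: 41 dibenzyl ether of the target (rings A and C O-benzyl; all other hydroxyls free; both lactones 3R,4R), via bis(silyl ether) diphenol 40 (not isolated)
Conditions: K2CO3 (3 equiv), MeOH/THF, 0 °C → rt, Ar; then 2 M HCl to pH 1, rt
Reagents that add atoms: none
Why: Methanolysis of the two aryl acetates, then acid solvolysis of the two tertiary silyl ethers in the same flask. Any lactone opened by methoxide recloses in acid onto its own C5 hydroxyl, and no stereocentre can epimerise because C3 is quaternary and C4 is not acidic.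

Step 25
Reactants: 41 dibenzyl ether of the target (rings A and C O-benzyl)
Product: 42 CNP0218652.1, (3R,4R)-3-hydroxy-3-{[2,2'-dihydroxy-5'-{[(3R,4R)-4-hydroxy-4-(4-hydroxy-3-methoxybenzyl)-5-oxotetrahydrofuran-3-yl]methyl}-3,3'-dimethoxybiphenyl-5-yl]methyl}-4-(4-hydroxy-3-methoxybenzyl)dihydrofuran-2(3H)-one
Conditions: H2 (1 atm), Pd/C, EtOAc/MeOH, rt
Reagents that add atoms: none
Why: Hydrogenolysis of the two aryl benzyl ethers; nothing else in the molecule is reducible under these conditions, and the oxidation-prone tetraphenol is formed only in the last, neutral step.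

## Compound list

1 | 4-(benzyloxy)-3-methoxybenzyl alcohol | COc1cc(CO)ccc1OCc1ccccc1 | starting material
2 | 4-(benzyloxy)-3-methoxybenzyl bromide | COc1cc(CBr)ccc1OCc1ccccc1 | intermediate
3 | dimethyl (R)-malate | COC(=O)C[C@@H](O)C(=O)OC | starting material
4 | dimethyl (2R,3S)-3-[4-(benzyloxy)-3-methoxybenzyl]-2-hydroxybutanedioate | COc1cc(C[C@@H]([C@@H](O)C(=O)OC)C(=O)OC)ccc1OCc1ccccc1 | intermediate
5 | (2R,3S)-3-[4-(benzyloxy)-3-methoxybenzyl]-2-hydroxybutanedioic acid | COc1cc(C[C@@H]([C@@H](O)C(=O)O)C(=O)O)ccc1OCc1ccccc1 | intermediate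
6 | (2S)-3-[4-(benzyloxy)-3-methoxyphenyl]-2-[(4R)-2,2-dimethyl-5-oxo-1,3-dioxolan-4-yl]propanoic acid | COc1cc(C[C@@H]([C@H]2OC(C)(C)OC2=O)C(=O)O)ccc1OCc1ccccc1 | intermediate
7 | (5R)-5-{(2R)-1-[4-(benzyloxy)-3-methoxyphenyl]-3-hydroxypropan-2-yl}-2,2-dimethyl-1,3-dioxolan-4-one (not isolated) | COc1cc(C[C@@H]([C@H]2OC(C)(C)OC2=O)CO)ccc1OCc1ccccc1 | intermediate
8 | (3R,4R)-4-[4-(benzyloxy)-3-methoxybenzyl]-3-hydroxydihydrofuran-2(3H)-one | COc1cc(C[C@@H]2COC(=O)[C@@H]2O)ccc1OCc1ccccc1 | intermediate
9 | 3-bromo-2-(bromomethyl)prop-1-ene | C=C(CBr)CBr | starting material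
10 | lithium (3R,4R)-4-[4-(benzyloxy)-3-methoxybenzyl]-3-[2-(bromomethyl)prop-2-en-1-yl]-2-oxotetrahydrofuran-3-olate (not isolated) | COc1cc(C[C@@H]2COC(=O)[C@@]2(O[Li])CC(=C)CBr)ccc1OCc1ccccc1 | intermediate
11 | (3R,4R)-4-[4-(benzyloxy)-3-methoxybenzyl]-3-[2-(bromomethyl)prop-2-en-1-yl]-3-[(triethylsilyl)oxy]dihydrofuran-2(3H)-one | COc1cc(C[C@@H]2COC(=O)[C@@]2(O[Si](CC)(CC)CC)CC(=C)CBr)ccc1OCc1ccccc1 | intermediate
12 | (3R,4R)-4-[4-(benzyloxy)-3-methoxybenzyl]-3-(3-bromo-2-oxopropyl)-3-[(triethylsilyl)oxy]dihydrofuran-2(3H)-one | COc1cc(C[C@@H]2COC(=O)[C@@]2(O[Si](CC)(CC)CC)CC(=O)CBr)ccc1OCc1ccccc1 | intermediate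
13 | 5-bromo-2-hydroxy-3-methoxybenzaldehyde | COc1cc(Br)cc(C=O)c1O | starting material
14 | 2-(benzyloxy)-5-bromo-3-methoxybenzaldehyde | COc1cc(Br)cc(C=O)c1OCc1ccccc1 | intermediate
15 | methyl 2-[(tert-butoxycarbonyl)amino]-2-(dimethoxyphosphoryl)acetate (racemic) | COC(=O)C(NC(=O)OC(C)(C)C)P(=O)(OC)OC | starting material
16 | methyl (Z)-3-[2-(benzyloxy)-5-bromo-3-methoxyphenyl]-2-[(tert-butoxycarbonyl)amino]prop-2-enoate | COC(=O)/C(NC(=O)OC(C)(C)C)=C/c1cc(Br)cc(OC)c1OCc1ccccc1 | intermediate
17 | methyl (Z)-2-amino-3-[2-(benzyloxy)-5-bromo-3-methoxyphenyl]prop-2-enoate (not isolated; present as its trifluoroacetate) | COC(=O)/C(N)=C/c1cc(Br)cc(OC)c1OCc1ccccc1 | intermediate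
18 | methyl 3-[2-(benzyloxy)-5-bromo-3-methoxyphenyl]-2-oxopropanoate | COC(=O)C(=O)Cc1cc(Br)cc(OC)c1OCc1ccccc1 | intermediate
19 | methyl 3-[2-(benzyloxy)-5-bromo-3-methoxyphenyl]-6-{(3R,4R)-4-[4-(benzyloxy)-3-methoxybenzyl]-2-oxo-3-[(triethylsilyl)oxy]tetrahydrofuran-3-yl}-2,5-dioxohexanoate (both C3 epimers) | COc1cc(C[C@@H]2COC(=O)[C@@]2(O[Si](CC)(CC)CC)CC(=O)CC(C(=O)C(=O)OC)c2cc(Br)cc(OC)c2OCc2ccccc2)ccc1OCc1ccccc1 | intermediate
20 | 3-[2-(benzyloxy)-5-bromo-3-methoxyphenyl]-6-{(3R,4R)-4-[4-(benzyloxy)-3-methoxybenzyl]-2-oxo-3-[(triethylsilyl)oxy]tetrahydrofuran-3-yl}-2,5-dioxohexanoic acid (both C3 epimers) | COc1cc(C[C@@H]2COC(=O)[C@@]2(O[Si](CC)(CC)CC)CC(=O)CC(C(=O)C(=O)O)c2cc(Br)cc(OC)c2OCc2ccccc2)ccc1OCc1ccccc1 | intermediate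
21 | acetic (2Z)-2-acetoxy-3-[2-(benzyloxy)-5-bromo-3-methoxyphenyl]-6-{(3R,4R)-lactone 1 C3 silyl ether}-5-oxohex-2-enoic anhydride (not isolated) | COc1cc(C[C@@H]2COC(=O)[C@@]2(O[Si](CC)(CC)CC)CC(=O)C/C(c2cc(Br)cc(OC)c2OCc2ccccc2)=C(/OC(C)=O)C(=O)OC(C)=O)ccc1OCc1ccccc1 | intermediate
22 | 4-[2-(benzyloxy)-5-bromo-3-methoxyphenyl]-6-({(3R,4R)-4-[4-(benzyloxy)-3-methoxybenzyl]-2-oxo-3-[(triethylsilyl)oxy]tetrahydrofuran-3-yl}methyl)-2-oxo-2H-pyran-3-yl acetate | COc1cc(C[C@@H]2COC(=O)[C@@]2(O[Si](CC)(CC)CC)CC2=CC(c3cc(Br)cc(OC)c3OCc3ccccc3)=C(OC(C)=O)C(=O)O2)ccc1OCc1ccccc1 | intermediate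
23 | 1,1-dimethoxyethene | C=C(OC)OC | starting material
24 | 4-acetoxy-5-[2-(benzyloxy)-5-bromo-3-methoxyphenyl]-8,8-dimethoxy-1-[(lactone 1 C3 silyl ether)methyl]-2-oxabicyclo[2.2.2]oct-5-en-3-one (not isolated; bridgehead configuration undefined) | COc1cc(C[C@@H]2COC(=O)[C@@]2(O[Si](CC)(CC)CC)CC23CC(OC)(OC)C(OC(C)=O)(C(=O)O2)C(c2cc(Br)cc(OC)c2OCc2ccccc2)=C3)ccc1OCc1ccccc1 | intermediate
25 | 2-[2-(benzyloxy)-5-bromo-3-methoxyphenyl]-6,6-dimethoxy-4-[(lactone 1 C3 silyl ether)methyl]cyclohexa-1,3-dien-1-yl acetate (not isolated) | COc1cc(C[C@@H]2COC(=O)[C@@]2(O[Si](CC)(CC)CC)CC2=CC(c3cc(Br)cc(OC)c3OCc3ccccc3)=C(OC(C)=O)C(OC)(OC)C2)ccc1OCc1ccccc1 | intermediate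
26 | 2'-(benzyloxy)-5'-bromo-3,3'-dimethoxy-5-({(3R,4R)-4-[4-(benzyloxy)-3-methoxybenzyl]-2-oxo-3-[(triethylsilyl)oxy]tetrahydrofuran-3-yl}methyl)biphenyl-2-yl acetate | COc1cc(C[C@@H]2COC(=O)[C@@]2(O[Si](CC)(CC)CC)Cc2cc(OC)c(OC(C)=O)c(-c3cc(Br)cc(OC)c3OCc3ccccc3)c2)ccc1OCc1ccccc1 | intermediate
27 | benzyl chloromethyl ether | ClCOCc1ccccc1 | starting material
28 | dimethyl (2R,3S)-3-[(benzyloxy)methyl]-2-hydroxybutanedioate | c1ccccc1COC[C@@H]([C@@H](O)C(=O)OC)C(=O)OC | intermediate
29 | (2R,3S)-3-[(benzyloxy)methyl]-2-hydroxybutanedioic acid | c1ccccc1COC[C@@H]([C@@H](O)C(=O)O)C(=O)O | intermediate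
30 | (2S)-3-(benzyloxy)-2-[(4R)-2,2-dimethyl-5-oxo-1,3-dioxolan-4-yl]propanoic acid | c1ccccc1COC[C@@H]([C@H]2OC(C)(C)OC2=O)C(=O)O | intermediate
31 | (5R)-5-[(2S)-1-(benzyloxy)-3-hydroxypropan-2-yl]-2,2-dimethyl-1,3-dioxolan-4-one (not isolated) | c1ccccc1COC[C@@H]([C@H]2OC(C)(C)OC2=O)CO | intermediate
32 | (3R,4R)-4-[(benzyloxy)methyl]-3-hydroxydihydrofuran-2(3H)-one | c1ccccc1COC[C@@H]1COC(=O)[C@@H]1O | intermediate
33 | lithium (3R,4R)-3-[4-(benzyloxy)-3-methoxybenzyl]-4-[(benzyloxy)methyl]-2-oxotetrahydrofuran-3-olate (not isolated) | c1ccccc1COC[C@@H]1COC(=O)[C@@]1(O[Li])Cc1ccc(OCc2ccccc2)c(OC)c1 | intermediate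
34 | (3R,4R)-3-[4-(benzyloxy)-3-methoxybenzyl]-4-[(benzyloxy)methyl]-3-[(triethylsilyl)oxy]dihydrofuran-2(3H)-one | c1ccccc1COC[C@@H]1COC(=O)[C@@]1(O[Si](CC)(CC)CC)Cc1ccc(OCc2ccccc2)c(OC)c1 | intermediate
35 | (3R,4R)-3-(4-hydroxy-3-methoxybenzyl)-4-(hydroxymethyl)-3-[(triethylsilyl)oxy]dihydrofuran-2(3H)-one | OC[C@@H]1COC(=O)[C@@]1(O[Si](CC)(CC)CC)Cc1ccc(O)c(OC)c1 | intermediate
36 | (3R,4R)-3-(4-hydroxy-3-methoxybenzyl)-4-(iodomethyl)-3-[(triethylsilyl)oxy]dihydrofuran-2(3H)-one | IC[C@@H]1COC(=O)[C@@]1(O[Si](CC)(CC)CC)Cc1ccc(O)c(OC)c1 | intermediate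
37 | 4-({(3R,4R)-4-(iodomethyl)-2-oxo-3-[(triethylsilyl)oxy]tetrahydrofuran-3-yl}methyl)-2-methoxyphenyl acetate | IC[C@@H]1COC(=O)[C@@]1(O[Si](CC)(CC)CC)Cc1ccc(OC(C)=O)c(OC)c1 | intermediate
38 | ({(3R,4R)-4-[4-(acetyloxy)-3-methoxybenzyl]-5-oxo-4-[(triethylsilyl)oxy]tetrahydrofuran-3-yl}methyl)zinc iodide (not isolated) | I[Zn]C[C@@H]1COC(=O)[C@@]1(O[Si](CC)(CC)CC)Cc1ccc(OC(C)=O)c(OC)c1 | intermediate
39 | fully protected dimer: rings A and C O-benzyl; rings B and D O-acetyl; C3 of both lactones O-triethylsilyl; both lactones (3R,4R) | COc1cc(C[C@@H]2COC(=O)[C@@]2(O[Si](CC)(CC)CC)Cc2cc(OC)c(OC(C)=O)c(-c3cc(C[C@@H]4COC(=O)[C@@]4(O[Si](CC)(CC)CC)Cc4ccc(OC(C)=O)c(OC)c4)cc(OC)c3OCc3ccccc3)c2)ccc1OCc1ccccc1 | intermediate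
40 | dimer with rings A and C O-benzyl; rings B and D free phenols; C3 of both lactones O-triethylsilyl; both lactones (3R,4R) (not isolated) | COc1cc(C[C@@H]2COC(=O)[C@@]2(O[Si](CC)(CC)CC)Cc2cc(OC)c(O)c(-c3cc(C[C@@H]4COC(=O)[C@@]4(O[Si](CC)(CC)CC)Cc4ccc(O)c(OC)c4)cc(OC)c3OCc3ccccc3)c2)ccc1OCc1ccccc1 | intermediate
41 | dibenzyl ether of the target: rings A and C O-benzyl; all other hydroxyls free; both lactones (3R,4R) | COc1cc(C[C@@H]2COC(=O)[C@@]2(O)Cc2cc(OC)c(O)c(-c3cc(C[C@@H]4COC(=O)[C@@]4(O)Cc4ccc(O)c(OC)c4)cc(OC)c3OCc3ccccc3)c2)ccc1OCc1ccccc1 | intermediate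
42 | CNP0218652.1, (3R,4R)-3-hydroxy-3-{[2,2'-dihydroxy-5'-{[(3R,4R)-4-hydroxy-4-(4-hydroxy-3-methoxybenzyl)-5-oxotetrahydrofuran-3-yl]methyl}-3,3'-dimethoxybiphenyl-5-yl]methyl}-4-(4-hydroxy-3-methoxybenzyl)dihydrofuran-2(3H)-one | COc1cc(C[C@@H]2COC(=O)[C@@]2(O)Cc2cc(OC)c(O)c(-c3cc(C[C@@H]4COC(=O)[C@@]4(O)Cc4ccc(O)c(OC)c4)cc(OC)c3O)c2)ccc1O | target

## Step count and least certain steps

Total: 25 steps. Longest linear sequence: 14 steps (steps 1–7, 11–14 and 23–25).

Step 14 (key step). The most likely failure is a cycloaddition that is too slow at temperatures the reagents tolerate. The pyrone is only moderately electron-poor, and its C3 terminus is crowded by the twisted ortho-substituted aryl group. Oligomerisation of the ketene acetal and transfer of the enol acetyl group to the methanol released could then overtake ring formation. The fallback keeps the annulation but changes the diene and the sequence. It sets out from 22. Mild methanolysis (K2CO3 cat., MeOH, 0 °C) would give the 3-hydroxy-2-pyrone F1. Tf2O and pyridine would convert it into the far more electron-poor pyrone triflate F2. F2 should add 23 at 80–100 °C through the bicyclic adduct F3 and the dihydroarene F4 (neither isolated) to give the ring B aryl triflate F5. Cleavage of the sulfonate with aqueous Et4NOH in dioxane, followed by acidification so that the lactone recloses, would give the ring B phenol F6. Acetylation (Ac2O, pyridine) returns to the route at 26. The price is four extra operations and one exposure of lactone 1 to hydroxide, which is why this is not the first choice.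

Step 13. The most likely failure is ring closure in the wrong sense: the C2 and C5 oxygens are 1,4-related, and a five-membered Paal–Knorr-type cyclodehydration to a furan-2-carboxylic acid could run before the C2 enol is capped. Alternatively, the material could rest as an open-chain enol acetate that does not lactonise. The fallback closes the ring at the ester stage instead of through an activated acid. It sets out from 19. Ac2O, Et3N and DMAP would give the methyl (2Z)-2-acetoxy-5-oxohex-2-enoate F7, in which C2 can no longer take part in furan formation. Acid-catalysed lactonisation of this δ-keto enoate (camphorsulfonic acid cat., PhMe, 90 °C, with removal of methanol) then comes back to the route at 22 and skips 20.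

Step 11. The most likely failure is alkylation on oxygen of the ambident arylpyruvate enolate, whose carbon terminus is flanked by an ortho-substituted aryl ring. Self-condensation of the bromo ketone after proton transfer is a second risk. The fallback replaces the enolate by a neutral carbon nucleophile that cannot be O-alkylated. It sets out from 18. Condensation with pyrrolidine (TsOH cat., PhMe, azeotropic removal of water) would give the pyrrolidine enamine F8. Stork enamine alkylation with 12 in MeCN would give the C-alkylated iminium bromide F9, which is hydrolysed in the same flask (AcOH/NaOAc/H2O) and comes back to the route at 19.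

Step 23. The most likely failure is slow transmetalation of the β-branched alkylzinc that sits next to a quaternary carbon. Protodezincation to the 4-methyl lactone, β-hydride elimination after transmetalation, or reduction of the aryl bromide would then take over. The fallback avoids a preformed organometallic. It sets out from 26 and 37 and joins them by a nickel-catalysed reductive cross-electrophile coupling (NiBr2·(MeOCH2CH2OMe) 10 mol %, 4,4'-di-tert-butyl-2,2'-bipyridine, Mn powder, NaI, DMA, 60 °C, slow addition of 37). Here the alkyl fragment reaches nickel as a radical and the aryl bromide by oxidative addition. It comes back to the route directly at 39 and makes no new compound on the way (F0).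

Further compounds
F1 | step 14 | 3-hydroxy-2-pyrone: 22 with OH in place of OAc on pyrone C3 | COc1cc(C[C@@H]2COC(=O)[C@@]2(O[Si](CC)(CC)CC)CC2=CC(c3cc(Br)cc(OC)c3OCc3ccccc3)=C(O)C(=O)O2)ccc1OCc1ccccc1
F2 | step 14 | pyrone triflate: 22 with OSO2CF3 in place of OAc on pyrone C3 | COc1cc(C[C@@H]2COC(=O)[C@@]2(O[Si](CC)(CC)CC)CC2=CC(c3cc(Br)cc(OC)c3OCc3ccccc3)=C(OS(=O)(=O)C(F)(F)F)C(=O)O2)ccc1OCc1ccccc1
F3 | step 14 | bicyclic adduct of F2 and 23: 24 with OSO2CF3 in place of OAc on C4 (bridgehead configuration undefined) | COc1cc(C[C@@H]2COC(=O)[C@@]2(O[Si](CC)(CC)CC)CC23CC(OC)(OC)C(OS(=O)(=O)C(F)(F)F)(C(=O)O2)C(c2cc(Br)cc(OC)c2OCc2ccccc2)=C3)ccc1OCc1ccccc1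
F4 | step 14 | dimethoxycyclohexadienyl triflate: 25 with OSO2CF3 in place of OAc | COc1cc(C[C@@H]2COC(=O)[C@@]2(O[Si](CC)(CC)CC)CC2=CC(c3cc(Br)cc(OC)c3OCc3ccccc3)=C(OS(=O)(=O)C(F)(F)F)C(OC)(OC)C2)ccc1OCc1ccccc1
F5 | step 14 | ring B aryl triflate: 26 with OSO2CF3 in place of OAc on ring B | COc1cc(C[C@@H]2COC(=O)[C@@]2(O[Si](CC)(CC)CC)Cc2cc(OC)c(OS(=O)(=O)C(F)(F)F)c(-c3cc(Br)cc(OC)c3OCc3ccccc3)c2)ccc1OCc1ccccc1
F6 | step 14 | ring B phenol: 26 with OH in place of OAc on ring B | COc1cc(C[C@@H]2COC(=O)[C@@]2(O[Si](CC)(CC)CC)Cc2cc(OC)c(O)c(-c3cc(Br)cc(OC)c3OCc3ccccc3)c2)ccc1OCc1ccccc1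
F7 | step 13 | methyl (2Z)-2-acetoxy-3-[2-(benzyloxy)-5-bromo-3-methoxyphenyl]-6-{(3R,4R)-4-[4-(benzyloxy)-3-methoxybenzyl]-2-oxo-3-[(triethylsilyl)oxy]tetrahydrofuran-3-yl}-5-oxohex-2-enoate | COc1cc(C[C@@H]2COC(=O)[C@@]2(O[Si](CC)(CC)CC)CC(=O)C/C(c2cc(Br)cc(OC)c2OCc2ccccc2)=C(/OC(C)=O)C(=O)OC)ccc1OCc1ccccc1
F8 | step 11 | methyl 3-[2-(benzyloxy)-5-bromo-3-methoxyphenyl]-2-(pyrrolidin-1-yl)prop-2-enoate | COC(=O)C(=Cc1cc(Br)cc(OC)c1OCc1ccccc1)N1CCCC1
F9 | step 11 | C-alkylated pyrrolidinium (iminium) bromide: 19 with C2=N+(CH2)4 in place of the C2 ketone (both C3 epimers) | COc1cc(C[C@@H]2COC(=O)[C@@]2(O[Si](CC)(CC)CC)CC(=O)CC(C(=[N+]3CCCC3)C(=O)OC)c3cc(Br)cc(OC)c3OCc3ccccc3)ccc1OCc1ccccc1.[Br-]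
F0 | step 23 | none | none
A1 | alternative 1 | bis[3-bromo-4,5-dibenzyl-5-(hydroxymethyl)-2-isoxazoline] on the benzyl-protected biaryl core | COc1cc(C[C@@H]2C(Br)=NO[C@]2(CO)Cc2cc(OC)c(OCc3ccccc3)c(-c3cc(C[C@@H]4C(Br)=NO[C@]4(CO)Cc4ccc(OCc5ccccc5)c(OC)c4)cc(OC)c3OCc3ccccc3)c2)ccc1OCc1ccccc1
A2 | alternative 1 | bis[(E)-2-benzyl-4-arylbut-2-en-1-ol] on the benzyl-protected biaryl core | COc1cc(C/C=C(/CO)Cc2cc(OC)c(OCc3ccccc3)c(-c3cc(C/C=C(/CO)Cc4ccc(OCc5ccccc5)c(OC)c4)cc(OC)c3OCc3ccccc3)c2)ccc1OCc1ccccc1
A3 | alternative 2 | 3-benzyloxy-3-benzyl-4-(2-aryl-1,3-dithian-2-yl)-5-menthyloxy lactone (lactone 2 with C5 as acetal and the ring C CH2 as dithiane) | S1CCCSC1(c1cc(OC)c(OCc2ccccc2)c(-c2cc(CO[Si](C)(C)C(C)(C)C)cc(OC)c2OCc2ccccc2)c1)[C@@H]1[C@@H](O[C@H]2C[C@@H](C)CC[C@@H]2C(C)C)OC(=O)[C@@]1(OCc1ccccc1)Cc1ccc(OCc2ccccc2)c(OC)c1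
A4 | alternative 2 | (5S)-3-(benzyloxy)-5-[(1S,2R,5S)-menthyloxy]furan-2(5H)-one | O=C1O[C@H](O[C@H]2C[C@@H](C)CC[C@@H]2C(C)C)C=C1OCc1ccccc1
A5 | alternative 2 | 2-aryl-1,3-dithiane of the biaryl (ring C dithiane; ring B with CH2OSi(t-Bu)Me2) | S1CCCSC1c1cc(OC)c(OCc2ccccc2)c(-c2cc(CO[Si](C)(C)C(C)(C)C)cc(OC)c2OCc2ccccc2)c1
A6 | alternative 3 | bis[(E)-2-benzyloxy-2,3-dibenzylhex-4-enoic acid] on the benzyl-protected biaryl core | COc1cc(C[C@@H]([C@](C(=O)O)(OCc2ccccc2)Cc2cc(OC)c(OCc3ccccc3)c(-c3cc(C[C@@H]([C@](C(=O)O)(OCc4ccccc4)Cc4ccc(OCc5ccccc5)c(OC)c4)/C=C/C)cc(OC)c3OCc3ccccc3)c2)/C=C/C)ccc1OCc1ccccc1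
A7 | alternative 3 | bis[(2R,3Z)-5-arylpent-3-en-2-yl 2-(benzyloxy)-3-arylpropanoate] on the benzyl-protected biaryl core (α-carbons of either configuration) | COc1cc(C/C=C\[C@@H](C)OC(=O)C(OCc2ccccc2)Cc2cc(OC)c(OCc3ccccc3)c(-c3cc(C/C=C\[C@@H](C)OC(=O)C(OCc4ccccc4)Cc4ccc(OCc5ccccc5)c(OC)c4)cc(OC)c3OCc3ccccc3)c2)ccc1OCc1ccccc1
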